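**Retrosynthetic overview**
1. 14 ⇒ 12: add water back across C2=C3 and put a MOM group on O7, so the isoflavone becomes a 3-hydroxyisoflavanone.
2. 12 ⇒ 10 (key): cut C3–C4, a bond between two carbonyl carbons. In the forward direction the ring A aldehyde carbon reacts as a carbene-bound acyl anion (Breslow enaminol) with the ring B aryl ketone.
3. 10 ⇒ 9 + 5: cut the O1–C2 ether (phenol + phenacyl bromide). The choice of phenol that is alkylated decides 6-prenyl versus 8-prenyl.
4. 9 ⇒ 6 + 7 (C-prenylation, then MOM on the para OH). 5 ⇒ 1 + 2 (chromenylation, then α-bromination).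
5. Ring order: the dimethylpyran on ring B is formed first (step 1) and the pyranone ring C last (step 6, aromatised in step 7).

Assumption: the target SMILES has no stereocentre and no stereogenic double bond, so isochandalone is achiral and there is no enantiomer to select. The one stereocentre formed on the way (C3 of 12) is made racemic and is destroyed in step 7.

**Step 1**
Reactants: 1 4-hydroxyacetophenone; 2 1,1-diethoxy-3-methylbut-2-ene (prenal diethyl acetal)
Product: 3 1-(2,2-dimethyl-2H-chromen-6-yl)ethan-1-one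
Conditions: 2 (1.5 equiv), 3-methylpyridine (0.5 equiv), p-xylene, 140 °C, EtOH distilled off, 24 h
Reagents that add atoms: none
Why: Amine-mediated chromenylation (transacetalisation of the phenol, loss of ethanol, [3,3] shift to an ortho-quinone methide, oxa-6π electrocyclisation) works best on electron-poor phenols such as 1, and the two ortho positions of 1 are equivalent, so only one isomer can form.

**Step 2**
Reactants: 3 1-(2,2-dimethyl-2H-chromen-6-yl)ethan-1-one
Product: 5 2-bromo-1-(2,2-dimethyl-2H-chromen-6-yl)ethan-1-one, via silyl enol ether 4 (not isolated)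
Conditions: Me3SiOTf (1.15 equiv), Et3N (1.3 equiv), CH2Cl2, 0 °C, 30 min; then N-bromosuccinimide (1.0 equiv), −78 to 0 °C, one pot
Reagents that add atoms: trimethylsilyl trifluoromethanesulfonate C[Si](C)(C)OS(=O)(=O)C(F)(F)F (Me3Si, in 4 only); N-bromosuccinimide O=C1CCC(=O)N1Br (Br, in 5)
Why: This is an electrophilic α-bromination of a silyl enol ether, in which soft enolisation gives 4, a far better nucleophile than the chromene C3=C4 bond, so one equivalent of N-bromosuccinimide at low temperature is consumed at the enol ether only.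

**Step 3**
Reactants: 6 2,4,6-trihydroxybenzaldehyde; 7 1-bromo-3-methylbut-2-ene (prenyl bromide)
Product: 8 2,4,6-trihydroxy-3-(3-methylbut-2-en-1-yl)benzaldehyde
Conditions: KOH (1.0 equiv), H2O, 0 °C; 7 (1.0 equiv) added slowly, 0 °C to rt, 3 h
Reagents that add atoms: none
Why: In this C-prenylation of an acylphloroglucinol, the water-solvated ambident phenolate is alkylated at carbon by SN2 on the allylic bromide, the two free ring positions of 6 are equivalent, and one equivalent each of base and bromide limits diprenylation (35–45 % expected on very cheap material).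

**Step 4**
Reactants: 8 2,4,6-trihydroxy-3-(3-methylbut-2-en-1-yl)benzaldehyde
Product: 9 2,6-dihydroxy-4-(methoxymethoxy)-3-(3-methylbut-2-en-1-yl)benzaldehyde
Conditions: MOMCl (1.05 equiv), iPr2NEt (1.1 equiv), CH2Cl2, 0 °C, 2 h
Reagents that add atoms: chloromethyl methyl ether COCCl
Why: In this selective Williamson-type O-alkylation, the 4-OH (para to the formyl group and the only phenol that cannot hydrogen-bond to it) is the most acidic and most nucleophilic, so one equivalent of MOMCl with a weak amine base caps it alone.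

**Step 5**
Reactants: 9 2,6-dihydroxy-4-(methoxymethoxy)-3-(3-methylbut-2-en-1-yl)benzaldehyde; 5 2-bromo-1-(2,2-dimethyl-2H-chromen-6-yl)ethan-1-one
Product: 10 6-[2-(2,2-dimethyl-2H-chromen-6-yl)-2-oxoethoxy]-2-hydroxy-4-(methoxymethoxy)-3-(3-methylbut-2-en-1-yl)benzaldehyde
Conditions: K2CO3 (1.1 equiv), MeCN, rt, 4–6 h
Reagents that add atoms: none
Why: In this Williamson etherification, the phenol between CHO and prenyl is the more hindered and more strongly chelated one, so the phenacyl bromide takes the OH next to the ring hydrogen (which places the prenyl group at C6 and not C8 of the isoflavone), and room temperature with mild base holds back Rap–Stoermer aldol closure to a 2-aroylbenzofuran.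

**Step 6 (key step)**
Reactants: 10 6-[2-(2,2-dimethyl-2H-chromen-6-yl)-2-oxoethoxy]-2-hydroxy-4-(methoxymethoxy)-3-(3-methylbut-2-en-1-yl)benzaldehyde
Product: 12 racemic 3-(2,2-dimethyl-2H-chromen-6-yl)-3,5-dihydroxy-7-(methoxymethoxy)-6-(3-methylbut-2-en-1-yl)-2,3-dihydro-4H-chromen-4-one, via Breslow enaminol 11 (not isolated)
Conditions: 2-(pentafluorophenyl)-6,7-dihydro-5H-pyrrolo[2,1-c][1,2,4]triazol-2-ium tetrafluoroborate (20 mol %), Et3N (30 mol %), degassed THF, argon, 45 °C, 12–24 h
Reagents that add atoms: 2-(pentafluorophenyl)-6,7-dihydro-5H-pyrrolo[2,1-c][1,2,4]triazol-2-ium tetrafluoroborate c1n(-c2c(F)c(F)c(F)c(F)c2F)nc2[n+]1CCC2.F[B-](F)(F)F (its carbene is bound in 11 only and is released on turnover; nothing of it stays in 12)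
Why: This is the N-heterocyclic-carbene-catalysed intramolecular crossed aldehyde–ketone benzoin reaction, known to turn 2-(2-aryl-2-oxoethoxy)benzaldehydes into 3-aryl-3-hydroxychroman-4-ones, in which the carbene adds to the hydrogen-bond-activated formyl group, proton transfer gives Breslow enaminol 11 whose former carbonyl carbon is now an acyl anion equivalent, and that carbon attacks the aryl ketone carbonyl 6-exo-trig to forge C4–C3 and close ring C, while the weak amine buffer (enough for the acidic N-C6F5 triazolium) spares the enolisable OCH2C=O unit and the new C3 stereocentre is deliberately left racemic because step 7 erases it.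

**Step 7**
Reactants: 12 racemic 3-(2,2-dimethyl-2H-chromen-6-yl)-3,5-dihydroxy-7-(methoxymethoxy)-6-(3-methylbut-2-en-1-yl)-2,3-dihydro-4H-chromen-4-one
Product: 14 isochandalone, via MOM isoflavone 13 (not isolated)
Conditions: Burgess reagent (methyl N-(triethylammoniosulfonyl)carbamate, 1.5 equiv), THF, 60 °C, 2 h; then MeOH and conc. HCl to about 0.5 M, 40 °C, 1–2 h, one pot
Reagents that add atoms: none
Why: Burgess dehydration (syn elimination of the tertiary sulfamate, for which only C2 carries β-hydrogens and C–O ionisation at C3 is helped by the para-alkoxyaryl group) gives the fully conjugated 4-pyranone 13 under neutral conditions that spare the prenyl and chromene alkenes and the inert chelated 5-OH, and brief methanolic HCl, routinely tolerated by ortho-prenylphenols and dimethylchromenes, then transacetalises the MOM group to release achiral 14.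

**Compound list**
1 | 4-hydroxyacetophenone | CC(=O)c1ccc(O)cc1 | starting material
2 | 1,1-diethoxy-3-methylbut-2-ene | CCOC(OCC)C=C(C)C | starting material
3 | 1-(2,2-dimethyl-2H-chromen-6-yl)ethan-1-one | CC(=O)c1ccc2c(c1)C=CC(C)(C)O2 | intermediate
4 | {[1-(2,2-dimethyl-2H-chromen-6-yl)ethenyl]oxy}trimethylsilane (not isolated) | C=C(O[Si](C)(C)C)c1ccc2c(c1)C=CC(C)(C)O2 | intermediate
5 | 2-bromo-1-(2,2-dimethyl-2H-chromen-6-yl)ethan-1-one | BrCC(=O)c1ccc2c(c1)C=CC(C)(C)O2 | intermediate
6 | 2,4,6-trihydroxybenzaldehyde | O=Cc1c(O)cc(O)cc1O | starting material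
7 | 1-bromo-3-methylbut-2-ene | CC(C)=CCBr | starting material
8 | 2,4,6-trihydroxy-3-(3-methylbut-2-en-1-yl)benzaldehyde | O=Cc1c(O)cc(O)c(CC=C(C)C)c1O | intermediate
9 | 2,6-dihydroxy-4-(methoxymethoxy)-3-(3-methylbut-2-en-1-yl)benzaldehyde | O=Cc1c(O)cc(OCOC)c(CC=C(C)C)c1O | intermediate
10 | 6-[2-(2,2-dimethyl-2H-chromen-6-yl)-2-oxoethoxy]-2-hydroxy-4-(methoxymethoxy)-3-(3-methylbut-2-en-1-yl)benzaldehyde | O=Cc1c(OCC(=O)c2ccc3c(c2)C=CC(C)(C)O3)cc(OCOC)c(CC=C(C)C)c1O | intermediate
11 | Breslow enaminol of 10 with 2-(pentafluorophenyl)-6,7-dihydro-5H-pyrrolo[2,1-c][1,2,4]triazol-3-ylidene (not isolated, alkene geometry undefined) | OC(=C1N(c2c(F)c(F)c(F)c(F)c2F)N=C2CCCN12)c1c(OCC(=O)c2ccc3c(c2)C=CC(C)(C)O3)cc(OCOC)c(CC=C(C)C)c1O | intermediate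
12 | 3-(2,2-dimethyl-2H-chromen-6-yl)-3,5-dihydroxy-7-(methoxymethoxy)-6-(3-methylbut-2-en-1-yl)-2,3-dihydro-4H-chromen-4-one (racemic at C3) | CC(C)=CCc1c(OCOC)cc2OCC(O)(c3ccc4c(c3)C=CC(C)(C)O4)C(=O)c2c1O | intermediate
13 | 3-(2,2-dimethyl-2H-chromen-6-yl)-5-hydroxy-7-(methoxymethoxy)-6-(3-methylbut-2-en-1-yl)-4H-chromen-4-one (not isolated) | CC(C)=CCc1c(OCOC)cc2occ(-c3ccc4c(c3)C=CC(C)(C)O4)c(=O)c2c1O | intermediate
14 | isochandalone, 3-(2,2-dimethyl-2H-chromen-6-yl)-5,7-dihydroxy-6-(3-methylbut-2-en-1-yl)-4H-chromen-4-one (achiral) | CC(C)=CCc1c(O)cc2occ(-c3ccc4c(c3)C=CC(C)(C)O4)c(=O)c2c1O | target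

**Step count**
- Total steps: 7.
- Longest linear sequence: 5 steps, either 3, 4, 5, 6, 7 from 6 or 1, 2, 5, 6, 7 from 1.

**Three steps most likely to fail**

Step 6. The aldehyde is very electron-rich, carries oxygen at both ortho positions, and sits next to an acidic phenol that can buffer the carbene away. Breslow formation may therefore stall, or aldol chemistry may take over. The fallback sets out from 10 and comes back at 12, and it changes the substrate class rather than tuning the catalyst. The chelated phenol of 10 is silylated (Et3SiCl, imidazole, DMF, rt) to the triethylsilyl ether of the keto-aldehyde F1. This proton-free substrate is cyclised with the same triazolium salt, now fully deprotonated by an equal amount of 1,8-diazabicyclo[5.4.0]undec-7-ene in toluene at rt, where the carbene concentration is far higher. That gives the 5-O-triethylsilyl 3-hydroxyisoflavanone F2. Et3N·3HF in THF then removes the silyl group to give 12.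

Step 5. The ether could form at the wrong ortho phenol, which would lead to the 8-prenyl series, or the product could close to a benzofuran. The fallback sets out from 6 (with 7 and 5) and comes back at 10. It fixes the regiochemistry by a sigmatropic sequence instead of by steric bias.
- 6 is protected twice (MOMCl 2.2 equiv, iPr2NEt, CH2Cl2) to 2-hydroxy-4,6-bis(methoxymethoxy)benzaldehyde F3.
- The remaining phenol is O-prenylated with 7 (K2CO3, DMF, 50 °C) to 2,4-bis(methoxymethoxy)-6-[(3-methylbut-2-en-1-yl)oxy]benzaldehyde F4.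
- Heating in N,N-diethylaniline at 200 °C triggers a para-Claisen–Cope cascade that puts the prenyl group between the two MOM ethers, para to the liberated phenol. This gives 6-hydroxy-2,4-bis(methoxymethoxy)-3-(3-methylbut-2-en-1-yl)benzaldehyde F5.
- The single free phenol is alkylated with 5 (K2CO3, MeCN, rt) to the bis-MOM keto-aldehyde F6.
- Dilute methanolic HCl at 0 °C removes only the carbonyl-flanked MOM group, which gives 10.

Step 3. Direct C-prenylation gives over-alkylated and O-alkylated by-products, and its yield may be too low. The fallback sets out from 6 (with 7) and comes back at 9, bypassing steps 3 and 4.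
- 6 is first capped at the para OH (MOMCl 1.05 equiv, iPr2NEt, CH2Cl2, 0 °C) to the symmetric 2,6-dihydroxy-4-(methoxymethoxy)benzaldehyde F7.
- One of its two equivalent phenols is O-prenylated with 7 (K2CO3, acetone, rt) to 2-hydroxy-4-(methoxymethoxy)-6-[(3-methylbut-2-en-1-yl)oxy]benzaldehyde F8.
- The same para-Claisen–Cope rearrangement (N,N-diethylaniline, 200 °C) moves the prenyl group to the carbon para to that oxygen, between the OH and the OMOM group. The product is 9.

**Further compounds**
F1 | step 6 | 6-[2-(2,2-dimethyl-2H-chromen-6-yl)-2-oxoethoxy]-4-(methoxymethoxy)-3-(3-methylbut-2-en-1-yl)-2-[(triethylsilyl)oxy]benzaldehyde | O=Cc1c(OCC(=O)c2ccc3c(c2)C=CC(C)(C)O3)cc(OCOC)c(CC=C(C)C)c1O[Si](CC)(CC)CC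
F2 | step 6 | 3-(2,2-dimethyl-2H-chromen-6-yl)-3-hydroxy-7-(methoxymethoxy)-6-(3-methylbut-2-en-1-yl)-5-[(triethylsilyl)oxy]-2,3-dihydro-4H-chromen-4-one (racemic) | CC(C)=CCc1c(OCOC)cc2OCC(O)(c3ccc4c(c3)C=CC(C)(C)O4)C(=O)c2c1O[Si](CC)(CC)CC
F3 | step 5 | 2-hydroxy-4,6-bis(methoxymethoxy)benzaldehyde | O=Cc1c(O)cc(OCOC)cc1OCOC
F4 | step 5 | 2,4-bis(methoxymethoxy)-6-[(3-methylbut-2-en-1-yl)oxy]benzaldehyde | O=Cc1c(OCC=C(C)C)cc(OCOC)cc1OCOC
F5 | step 5 | 6-hydroxy-2,4-bis(methoxymethoxy)-3-(3-methylbut-2-en-1-yl)benzaldehyde | O=Cc1c(O)cc(OCOC)c(CC=C(C)C)c1OCOC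
F6 | step 5 | 6-[2-(2,2-dimethyl-2H-chromen-6-yl)-2-oxoethoxy]-2,4-bis(methoxymethoxy)-3-(3-methylbut-2-en-1-yl)benzaldehyde | O=Cc1c(OCC(=O)c2ccc3c(c2)C=CC(C)(C)O3)cc(OCOC)c(CC=C(C)C)c1OCOC
F7 | step 3 | 2,6-dihydroxy-4-(methoxymethoxy)benzaldehyde | O=Cc1c(O)cc(OCOC)cc1O
F8 | step 3 | 2-hydroxy-4-(methoxymethoxy)-6-[(3-methylbut-2-en-1-yl)oxy]benzaldehyde | O=Cc1c(O)cc(OCOC)cc1OCC=C(C)C
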